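**Retrosynthetic overview**
- The strategy rests on the 1,3-dioxygenated six-membered carbocycle: C1 (secondary allylic carbinol), C2=C3, C4, C5 (tertiary carbinol carrying the 16-phenylhexadec-12-enyl chain) and C6 (methylene between the two carbinols). A C5 hydroxyl β to a C1 carbonyl is an aldol retron.
- C1–OH comes from a cis-selective 1,2-reduction of a C2=C3 enone, and the enone from desaturation of the silyl-protected saturated ketol.
- Key disconnection C5–C6: a chiral-amine-catalysed intramolecular aldol addition of acyclic (Z)-22-phenyldocos-18-ene-2,6-dione. It closes the only ring made in the route (the phenyl ring is bought) and sets C5.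
- The diketone comes from the Weinreb amide of (Z)-17-phenylheptadec-13-enoic acid and the Grignard reagent of ketal-protected 5-chloropentan-2-one. The acid comes from acetylide alkylation of 12-bromododecanoic acid with 5-phenylpent-1-yne, then Lindlar reduction.

Key step: step 5

Remark: the SMILES is read as the cis-diol with S configuration at both carbinol carbons and a Z chain olefin; the ring numbering above is used for all ring compounds.

**Route**

Step 1
Reactants: 1 5-phenylpent-1-yne; 2 12-bromododecanoic acid
Product: 6 17-phenylheptadec-13-ynoic acid, via lithium 5-phenylpent-1-ynide 3 (not isolated), via lithium 12-bromododecanoate 4 (not isolated), via lithium 17-phenylheptadec-13-ynoate 5 (not isolated)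
Conditions: 1 (2.2 equiv), n-BuLi (2.1 equiv), THF, −78 to 0 °C; then 2, DMPU, 0 to 40 °C; 1 M HCl work-up
Reagents that add atoms: none
Why: SN2 alkylation of a lithium acetylide by a primary bromide; the first equivalent of acetylide turns the acid into its carboxylate, which is inert to further acetylide, and DMPU provides the polarity needed for the displacement.

Step 2
Reactants: 6 17-phenylheptadec-13-ynoic acid
Product: 7 (Z)-17-phenylheptadec-13-enoic acid
Conditions: H2 (1 atm), Pd/CaCO3 poisoned with Pb(OAc)2 (Lindlar type), quinoline, EtOAc, 20 °C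
Reagents that add atoms: none
Why: Lindlar semihydrogenation delivers both hydrogens to one face of the alkyne on the poisoned palladium surface, so the Z olefin should form and reduction should stop there, with the acid and the arene untouched.

Step 3
Reactants: 7 (Z)-17-phenylheptadec-13-enoic acid
Product: 9 (Z)-N-methoxy-N-methyl-17-phenylheptadec-13-enamide, via acyl imidazole 8 (not isolated)
Conditions: CDI, CH2Cl2, 20 °C; then MeNH(OMe)·HCl, 20 °C
Reagents that add atoms: N,O-dimethylhydroxylamine hydrochloride, CNOC.Cl
Why: Weinreb amide formation through the acyl imidazole is a standard carboxyl activation under near-neutral conditions that leaves the Z olefin alone.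

Step 4
Reactants: 9 (Z)-N-methoxy-N-methyl-17-phenylheptadec-13-enamide; 10 2-(3-chloropropyl)-2-methyl-1,3-dioxolane
Product: 14 (Z)-22-phenyldocos-18-ene-2,6-dione, via ketal Grignard reagent 11 (not isolated), via magnesium hemiaminal adduct 12 (not isolated), via keto ketal 13 (not isolated)
Conditions: 10, Mg, I2 (cat.), THF, 65 °C; then 9, THF, 0 °C; then 2 M HCl, THF, 20 °C
Reagents that add atoms: water, O
Why: Grignard addition to a Weinreb amide stops at the chelated tetrahedral adduct so no tertiary alcohol forms, and the aqueous acid quench collapses the adduct to the ketone and hydrolyses the dioxolane (acetal hydrolysis) in the same pot.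

Step 5
Reactants: 14 (Z)-22-phenyldocos-18-ene-2,6-dione
Product: 17 (S)-3-hydroxy-3-[(Z)-16-phenylhexadec-12-enyl]cyclohexanone, via proline enamine 15 (not isolated), via cyclised iminium carboxylate 16 (not isolated)
Conditions: (R)-proline (0.3 equiv), DMSO, 20 °C, stopped when 14 is consumed
Reagents that add atoms: none
Why: (R)-Proline condenses with the unhindered methyl ketone of 14 to give the terminal enamine 15, whose CH2 carbon (ring C6) adds to the chain ketone (ring C5) while the carboxylic acid protonates the developing alkoxide, and water then hydrolyses iminium 16 and returns the catalyst. The closest known reaction is the proline-catalysed intramolecular aldol addition of the Hajos–Parrish type, which under these mild conditions should stop at the ketol. The cyclohexanone ring closes in the 6-(enolendo)-exo-trig mode by forming the C5–C6 bond. The C5 stereocentre is set by the catalyst through a chair transition state with the anti enamine, the acid-bound carbonyl oxygen axial and the long chain equatorial; transposing the arrangement that gives the (3aS,7aS) bicyclic ketol with (S)-proline, the (R) catalyst should give the (S) carbinol here. The step needs site selectivity between the two ketones, which is secured because proline forms enamines from methyl ketones far faster than from ketones flanked by two methylenes and because the internal enamine of the methyl ketone could only close a four-membered ring. Enantioface selection at an acyclic dialkyl ketone is an extrapolation from the triketone and heptane-2,6-dione cases and is the main uncertainty of the route.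

Step 6
Reactants: 17 (S)-3-hydroxy-3-[(Z)-16-phenylhexadec-12-enyl]cyclohexanone
Product: 18 (S)-3-[(Z)-16-phenylhexadec-12-enyl]-3-(triethylsilyloxy)cyclohexanone
Conditions: TESOTf, 2,6-lutidine, CH2Cl2, −78 to −40 °C
Reagents that add atoms: triethylsilyl trifluoromethanesulfonate, CC[Si](CC)(CC)OS(=O)(=O)C(F)(F)F
Why: O-silylation of the tertiary alcohol with a silyl triflate and a hindered pyridine base is fast at low temperature, should outrun enol silane formation, and removes the free aldol hydroxyl that would otherwise undergo retro-aldol cleavage under the base of step 7.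

Step 7
Reactants: 18 (S)-3-[(Z)-16-phenylhexadec-12-enyl]-3-(triethylsilyloxy)cyclohexanone
Product: 20 (S)-5-[(Z)-16-phenylhexadec-12-enyl]-5-(triethylsilyloxy)-1-(trimethylsilyloxy)cyclohex-1-ene, via lithium enolate 19 (not isolated)
Conditions: LiN(i-Pr)2, TMSCl (present from the start), THF, −78 °C; Et3N, pentane work-up
Reagents that add atoms: chlorotrimethylsilane, C[Si](C)(C)Cl
Why: Kinetic deprotonation with in situ silyl trapping should take the proton from the unhindered C2 methylene and not from C6, which is neopentyl-like and adjacent to the silyloxy-bearing carbon, and the resulting C1–C2 enolate has no β-leaving group.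

Step 8
Reactants: 20 (S)-5-[(Z)-16-phenylhexadec-12-enyl]-5-(triethylsilyloxy)-1-(trimethylsilyloxy)cyclohex-1-ene
Product: 22 (S)-5-[(Z)-16-phenylhexadec-12-enyl]-5-(triethylsilyloxy)cyclohex-2-en-1-one, via carbon-bound palladium enolate 21 (not isolated)
Conditions: Pd(OAc)2 (1.1 equiv), MeCN, 20 °C
Reagents that add atoms: none
Why: Saegusa–Ito oxidation: the enol silane transmetallates to a palladium enolate and β-hydride elimination from C3 gives the C2=C3 enone; the isolated dialkyl olefin of the chain is a much poorer partner for electrophilic divalent palladium than the enol silane, and C5 is not involved.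

Step 9
Reactants: 22 (S)-5-[(Z)-16-phenylhexadec-12-enyl]-5-(triethylsilyloxy)cyclohex-2-en-1-one
Product: 23 (1S,5S)-5-[(Z)-16-phenylhexadec-12-enyl]-5-(triethylsilyloxy)cyclohex-2-en-1-ol
Conditions: NaBH4, CeCl3·7H2O, MeOH, −78 °C
Reagents that add atoms: none
Why: Luche 1,2-reduction: with the chain pseudo-equatorial and the C5 silyloxy group pseudo-axial, hydride should enter the cerium-activated carbonyl on the face anti to that silyloxy group, placing the new C1 hydroxyl cis to the C5 oxygen and so setting (1S), while the hard reagent suppresses conjugate reduction.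

Step 10
Reactants: 23 (1S,5S)-5-[(Z)-16-phenylhexadec-12-enyl]-5-(triethylsilyloxy)cyclohex-2-en-1-ol
Product: 24 (1S,3S)-1-[(Z)-16-phenylhexadec-12-enyl]cyclohex-4-ene-1,3-diol (the target, cis-diol)
Conditions: HF·pyridine, pyridine, THF, 0 to 20 °C
Reagents that add atoms: none
Why: Fluoride-driven Si–O cleavage under pyridine-buffered conditions should remove the tertiary triethylsilyl ether without ionising the allylic alcohol or touching either stereocentre.

**Compound list**
1 | 5-phenylpent-1-yne | C#CCCCc1ccccc1 | starting material
2 | 12-bromododecanoic acid | OC(=O)CCCCCCCCCCCBr | starting material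
3 | lithium 5-phenylpent-1-ynide | [Li]C#CCCCc1ccccc1 | intermediate
4 | lithium 12-bromododecanoate | [Li+].[O-]C(=O)CCCCCCCCCCCBr | intermediate
5 | lithium 17-phenylheptadec-13-ynoate | [Li+].[O-]C(=O)CCCCCCCCCCCC#CCCCc1ccccc1 | intermediate
6 | 17-phenylheptadec-13-ynoic acid | OC(=O)CCCCCCCCCCCC#CCCCc1ccccc1 | intermediate
7 | (Z)-17-phenylheptadec-13-enoic acid | OC(=O)CCCCCCCCCCC/C=C\CCCc1ccccc1 | intermediate
8 | (Z)-1-(imidazol-1-yl)-17-phenylheptadec-13-en-1-one (acyl imidazole) | O=C(n1ccnc1)CCCCCCCCCCC/C=C\CCCc2ccccc2 | intermediate
9 | (Z)-N-methoxy-N-methyl-17-phenylheptadec-13-enamide | CON(C)C(=O)CCCCCCCCCCC/C=C\CCCc1ccccc1 | intermediate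
10 | 2-(3-chloropropyl)-2-methyl-1,3-dioxolane | CC1(CCCCl)OCCO1 | starting material
11 | [3-(2-methyl-1,3-dioxolan-2-yl)propyl]magnesium chloride (ketal Grignard reagent) | CC1(CCC[Mg]Cl)OCCO1 | intermediate
12 | chloromagnesium salt of the N-methoxy-N-methyl hemiaminal from 9 and 11 (magnesium hemiaminal adduct) | CON(C)C(O[Mg]Cl)(CCCC1(C)OCCO1)CCCCCCCCCCC/C=C\CCCc2ccccc2 | intermediate
13 | (Z)-1-(2-methyl-1,3-dioxolan-2-yl)-20-phenylicos-16-en-4-one (keto ketal) | CC1(CCCC(=O)CCCCCCCCCCC/C=C\CCCc2ccccc2)OCCO1 | intermediate
14 | (Z)-22-phenyldocos-18-ene-2,6-dione | CC(=O)CCCC(=O)CCCCCCCCCCC/C=C\CCCc1ccccc1 | intermediate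
15 | (R)-proline enamine of the methyl ketone of 14 | OC(=O)[C@H]1CCCN1C(=C)CCCC(=O)CCCCCCCCCCC/C=C\CCCc2ccccc2 | intermediate
16 | cyclised iminium carboxylate, (R)-proline iminium of 17 | [O-]C(=O)[C@H]1CCC[N+]1=C3CCC[C@@](O)(CCCCCCCCCCC/C=C\CCCc2ccccc2)C3 | intermediate
17 | (S)-3-hydroxy-3-[(Z)-16-phenylhexadec-12-enyl]cyclohexanone | O=C1CCC[C@@](O)(CCCCCCCCCCC/C=C\CCCc2ccccc2)C1 | intermediate
18 | (S)-3-[(Z)-16-phenylhexadec-12-enyl]-3-(triethylsilyloxy)cyclohexanone | O=C1CCC[C@@](O[Si](CC)(CC)CC)(CCCCCCCCCCC/C=C\CCCc2ccccc2)C1 | intermediate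
19 | lithium C1–C2 enolate of 18 | [Li]OC1=CCC[C@@](O[Si](CC)(CC)CC)(CCCCCCCCCCC/C=C\CCCc2ccccc2)C1 | intermediate
20 | (S)-5-[(Z)-16-phenylhexadec-12-enyl]-5-(triethylsilyloxy)-1-(trimethylsilyloxy)cyclohex-1-ene | C[Si](C)(C)OC1=CCC[C@@](O[Si](CC)(CC)CC)(CCCCCCCCCCC/C=C\CCCc2ccccc2)C1 | intermediate
21 | C2-bound acetoxypalladium enolate of 18 (configuration at C2 undefined) | CC(=O)O[Pd]C1CC[C@@](O[Si](CC)(CC)CC)(CCCCCCCCCCC/C=C\CCCc2ccccc2)CC1=O | intermediate
22 | (S)-5-[(Z)-16-phenylhexadec-12-enyl]-5-(triethylsilyloxy)cyclohex-2-en-1-one | O=C1C=CC[C@@](O[Si](CC)(CC)CC)(CCCCCCCCCCC/C=C\CCCc2ccccc2)C1 | intermediate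
23 | (1S,5S)-5-[(Z)-16-phenylhexadec-12-enyl]-5-(triethylsilyloxy)cyclohex-2-en-1-ol | O[C@@H]1C=CC[C@@](O[Si](CC)(CC)CC)(CCCCCCCCCCC/C=C\CCCc2ccccc2)C1 | intermediate
24 | (1S,3S)-1-[(Z)-16-phenylhexadec-12-enyl]cyclohex-4-ene-1,3-diol | O[C@@H]1C=CC[C@@](O)(CCCCCCCCCCC/C=C\CCCc2ccccc2)C1 | target

**Step count**
Total steps: 10. Longest linear sequence: 10 steps (from 1 and 2; compound 10 enters in step 4).

**Steps most likely to fail**

Step 5. Enantioface discrimination at a ketone flanked by two methylenes may be weak, closure onto an unactivated dialkyl ketone may be slow, and the ketol may drift into dehydration. If only the sense of induction is reversed, (S)-proline is used instead. The fallback sets out from diketone 14 and gives up the direct asymmetric closure. Pyrrolidine and AcOH in toluene at 60 °C should drive the same methyl-side enamine aldol through to dehydration, giving achiral 3-[(Z)-16-phenylhexadec-12-enyl]cyclohex-2-en-1-one F1; ketol 17 of low enantiopurity can be brought to the same enone by acid-catalysed dehydration. Copper-catalysed enantioselective conjugate borylation (CuCl, NaOt-Bu, a chiral bisphosphine such as QuinoxP* in the enantiomer that gives the R boronate, B2pin2, MeOH, THF; the active species is a boryl complex of monovalent copper) should then give (R)-3-[(Z)-16-phenylhexadec-12-enyl]-3-(4,4,5,5-tetramethyl-1,3,2-dioxaborolan-2-yl)cyclohexanone F2. Stereoretentive oxidation of the C–B bond (NaBO3·4H2O, THF/H2O) rejoins the route at ketol 17. Both operations are established for 3-alkylcyclohexenones, and the isolated chain olefin is not a substrate for the copper boryl species.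

Step 9. Hydride may prefer the usual axial trajectory, syn to the C5 silyloxy group, so that facial selectivity favours the trans alcohol. The fallback sets out from enone 22: the reduction is run as before and the epimer (1R,5S)-5-[(Z)-16-phenylhexadec-12-enyl]-5-(triethylsilyloxy)cyclohex-2-en-1-ol F3 is collected. A Mitsunobu reaction (4-nitrobenzoic acid, PPh3, DIAD, THF, 0 °C) should invert C1 by SN2 displacement to give (1S,5S)-5-[(Z)-16-phenylhexadec-12-enyl]-5-(triethylsilyloxy)cyclohex-2-en-1-yl 4-nitrobenzoate F4. Methanolysis (K2CO3, MeOH) rejoins the route at alcohol 23.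

Step 7. Deprotonation may occur in part at C6, followed by β-elimination of silanolate towards the 3-alkylcyclohexenone; in step 8 that follows, palladium hydride may also isomerise the Z chain olefin. The fallback sets out from silyl ketone 18 and goes directly to enone 22 without an enolate and without palladium: 2-iodoxybenzoic acid (IBX) in DMSO/fluorobenzene at 65 °C dehydrogenates the ketone. Only the C2–C3 pair carries the vicinal hydrogens required, because C5 is fully substituted, so the regiochemistry is fixed by the substrate. No new compound arises on this way (F0).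

**Further compounds**
F1 | step 5 | 3-[(Z)-16-phenylhexadec-12-enyl]cyclohex-2-en-1-one | O=C1C=C(CCCCCCCCCCC/C=C\CCCc2ccccc2)CCC1
F2 | step 5 | (R)-3-[(Z)-16-phenylhexadec-12-enyl]-3-(4,4,5,5-tetramethyl-1,3,2-dioxaborolan-2-yl)cyclohexanone | O=C1CCC[C@@](B2OC(C)(C)C(C)(C)O2)(CCCCCCCCCCC/C=C\CCCc3ccccc3)C1
F3 | step 9 | (1R,5S)-5-[(Z)-16-phenylhexadec-12-enyl]-5-(triethylsilyloxy)cyclohex-2-en-1-ol | O[C@H]1C=CC[C@@](O[Si](CC)(CC)CC)(CCCCCCCCCCC/C=C\CCCc2ccccc2)C1
F4 | step 9 | (1S,5S)-5-[(Z)-16-phenylhexadec-12-enyl]-5-(triethylsilyloxy)cyclohex-2-en-1-yl 4-nitrobenzoate | [O-][N+](=O)c3ccc(cc3)C(=O)O[C@@H]1C=CC[C@@](O[Si](CC)(CC)CC)(CCCCCCCCCCC/C=C\CCCc2ccccc2)C1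
F0 | step 7 | none | none
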